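**Plan**
- Retrosynthesis: the C6 prenyl group is traced back to an O5 1,1-dimethylallyl ether (C6–C1'' cut, Claisen), the pyranone is opened at O1–C8a, and the C3=C4 bond is cut into an aldehyde carbon (C4) and an arylacetic acid (C3, C2).
- Forward: 2,4-dihydroxyphenylacetic acid is converted into its bis-pivalate and condensed with MOM-protected 2-hydroxy-4-methoxybenzaldehyde. The resulting E-diarylacrylic acid is closed to the coumarin by photocatalytic E→Z isomerisation and C–H lactonisation; the pyranone (O1–C8a) is the only ring formed.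
- Enabling feature: ring A (C4a, C5–C8, C8a) carries oxygen on C5, C7 and C8a. The aldehyde already holds the C5 and C7 oxygens in differentiated form (OH → O5, OMe → O7), and its single unsubstituted ortho carbon becomes C8a, so O1 can be delivered last from the carboxyl group.
- End game: O5 is unmasked, converted into the 1,1-dimethylallyl ether, shifted to C6, and the ring-B pivalates are removed.
- Stereochemistry: none to set; the acrylic acid geometry is corrected within the key step and the prenyl alkene has two identical methyl groups.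

Key step: step 6

Assumption: the target has no stereocentre, so "single enantiomer" places no demand on the route; the only geometric element handled is the E/Z geometry of the acrylic acid.

**Step 1**
Reactants: 1 2-(2,4-dihydroxyphenyl)acetic acid
Product: 2 benzyl 2-(2,4-dihydroxyphenyl)acetate
Conditions: BnBr, KHCO3, DMF, rt
Reagents that add atoms: benzyl bromide, BrCc1ccccc1
Why: Carboxylate alkylation (SN2 esterification) is selective because bicarbonate deprotonates only the carboxylic acid, and masking the acid first keeps the ortho phenol from lactonising to a benzofuran-2(3H)-one when the acylating agent is added in step 2.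

**Step 2**
Reactants: 2 benzyl 2-(2,4-dihydroxyphenyl)acetate
Product: 3 benzyl 2-[2,4-bis(pivaloyloxy)phenyl]acetate
Conditions: PivCl, pyridine, DMAP (cat.), CH2Cl2, 0 °C → rt
Reagents that add atoms: pivaloyl chloride, CC(C)(C)C(Cl)=O
Why: DMAP-catalysed O-acylation esterifies both phenols, and hindered pivalates are chosen because they should resist acyl exchange in hot acetic anhydride, survive the later Lewis acid, DBU and hydrogenation conditions, and make ring B too electron-poor to be oxidised in step 6.

**Step 3**
Reactants: 3 benzyl 2-[2,4-bis(pivaloyloxy)phenyl]acetate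
Product: 4 2-[2,4-bis(pivaloyloxy)phenyl]acetic acid
Conditions: H2 (1 atm), 10% Pd/C, EtOAc, rt
Reagents that add atoms: none
Why: Catalytic hydrogenolysis of the benzyl ester frees the acid under neutral conditions that leave aryl pivalates untouched.

**Step 4**
Reactants: 5 2-hydroxy-4-methoxybenzaldehyde
Product: 6 4-methoxy-2-(methoxymethoxy)benzaldehyde
Conditions: MOMCl, iPr2NEt, CH2Cl2, 0 °C → rt
Reagents that add atoms: chloromethyl methyl ether, COCCl
Why: Base-mediated O-alkylation of the phenol (acetal protection) installs an ortho oxygen substituent that, unlike an ester, cannot transfer an acyl group or lactonise during the condensation and can later be removed without touching the pivalates.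

**Step 5**
Reactants: 4 2-[2,4-bis(pivaloyloxy)phenyl]acetic acid; 6 4-methoxy-2-(methoxymethoxy)benzaldehyde
Product: 7 (E)-2-[2,4-bis(pivaloyloxy)phenyl]-3-[4-methoxy-2-(methoxymethoxy)phenyl]prop-2-enoic acid (aryl rings cis)
Conditions: Ac2O, Et3N, 100 °C; then H2O, 60 °C; aq. citric acid, 0 °C
Reagents that add atoms: none
Why: In this Perkin condensation of an arylacetic acid the mixed-anhydride enolate adds to the aldehyde and β-acetoxy elimination should give the thermodynamically preferred E-acid with the two aryl groups cis, while the acetal on ring A and the hindered pivalates on ring B offer no path to a lactone.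

**Step 6**
Reactants: 7 (E)-2-[2,4-bis(pivaloyloxy)phenyl]-3-[4-methoxy-2-(methoxymethoxy)phenyl]prop-2-enoic acid
Product: 9 3-[2,4-bis(pivaloyloxy)phenyl]-7-methoxy-5-(methoxymethoxy)coumarin, via Z-acid 8 (not isolated)
Conditions: (−)-riboflavin (10 mol%), O2 (1 atm), 402 nm LEDs, MeCN/MeOH 1:1, rt
Reagents that add atoms: none
Why: Proposed new method: triplet energy transfer from excited riboflavin should excite the planar cinnamoyl chromophore of 7 (ring B is held out of conjugation by its ortho pivaloyloxy group) and give Z-acid 8, whose ring A is twisted by the cis carboxyl group and is a poorer energy acceptor; a second excited flavin then oxidises the dialkoxystyrene unit of 8 by single-electron transfer, the carboxylate adds to C8a, and a further oxidation with loss of the C8a proton rearomatises ring A while O2 returns the reduced flavin and leaves H2O2. The closest known reaction type is the flavin-photocatalysed E→Z isomerisation and oxidative lactonisation of β-substituted cinnamic acids to 4-substituted coumarins, supported by the dehydrogenative lactonisation of biaryl-2-carboxylic acids; an α-aryl acid without a β-substituent and with a 2,4-dioxygenated ring has not been shown. The pyranone closes by attack of oxygen on the sp2 carbon C8a in a six-membered, formally 6-endo-trig mode, the C4a–C8a π bond lying inside the new ring. No stereocentre is formed, and the alkene geometry is fixed by the ring closure itself. The step needs site selectivity for C8a–H over ipso attack at C5–OMOM and chemoselectivity for ring A over ring B: C8a is the only unsubstituted ortho carbon, the MOM ether should turn away from the carboxyl group in the reactive rotamer of 8, an ipso adduct cannot rearomatise by proton loss and should revert, the irreversible C–H cyclisation drains even an unfavourable E/Z mixture, and the bis-pivalate ring B is too electron-poor to be oxidised.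

**Step 7**
Reactants: 9 3-[2,4-bis(pivaloyloxy)phenyl]-7-methoxy-5-(methoxymethoxy)coumarin
Product: 10 3-[2,4-bis(pivaloyloxy)phenyl]-5-hydroxy-7-methoxycoumarin
Conditions: ZnBr2, n-PrSH, CH2Cl2, 0 °C → rt
Reagents that add atoms: none
Why: Lewis-acid activation of the acetal and capture of the methoxymethyl cation by the thiol (soft-nucleophile acetal cleavage) should free O5 quickly under conditions that do not touch aryl pivalates or the lactone.

**Step 8**
Reactants: 10 3-[2,4-bis(pivaloyloxy)phenyl]-5-hydroxy-7-methoxycoumarin
Product: 11 3-[2,4-bis(pivaloyloxy)phenyl]-7-methoxy-5-(2-methylbut-3-yn-2-yloxy)coumarin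
Conditions: 3-chloro-3-methylbut-1-yne, CuCl2·2H2O (cat.), DBU, MeCN, 0 °C
Reagents that add atoms: 3-chloro-3-methylbut-1-yne, CC(C)(Cl)C#C
Why: Copper-catalysed propargylic etherification proceeds through a copper-bound propargyl/allenylidene electrophile and therefore forms the tertiary alkyl aryl ether that SN2 chemistry cannot, with the O5 phenoxide as the only nucleophile present.

**Step 9**
Reactants: 11 3-[2,4-bis(pivaloyloxy)phenyl]-7-methoxy-5-(2-methylbut-3-yn-2-yloxy)coumarin
Product: 12 3-[2,4-bis(pivaloyloxy)phenyl]-7-methoxy-5-(2-methylbut-3-en-2-yloxy)coumarin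
Conditions: H2 (1 atm), Lindlar catalyst, quinoline, EtOAc, rt
Reagents that add atoms: none
Why: Lindlar semi-hydrogenation should stop at the terminal alkene and leave the conjugated, trisubstituted C3=C4 bond of the coumarin and the esters alone.

**Step 10**
Reactants: 12 3-[2,4-bis(pivaloyloxy)phenyl]-7-methoxy-5-(2-methylbut-3-en-2-yloxy)coumarin
Product: 14 3-[2,4-bis(pivaloyloxy)phenyl]-5-hydroxy-7-methoxy-6-(3-methylbut-2-enyl)coumarin, via ortho-dienone 13 (not isolated)
Conditions: PhNEt2 (degassed), 130 °C
Reagents that add atoms: none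
Why: In this aromatic Claisen rearrangement the [3,3] shift through a chair transition state delivers the allyl terminus to C6, the only unsubstituted ortho carbon of O5 (C4a is quaternary), with allylic transposition that turns the 1,1-dimethylallyl ether into the prenyl group, and tautomerisation of dienone 13 restores the 5-OH.

**Step 11**
Reactants: 14 3-[2,4-bis(pivaloyloxy)phenyl]-5-hydroxy-7-methoxy-6-(3-methylbut-2-enyl)coumarin
Product: 15 3-(2,4-dihydroxyphenyl)-5-hydroxy-7-methoxy-6-(3-methylbut-2-enyl)coumarin
Conditions: K2CO3, MeOH (degassed), 0 °C → rt; then aq. citric acid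
Reagents that add atoms: none
Why: Base-catalysed transesterification (methanolysis) cleaves the activated aryl pivalates, and any methoxide-opened Z-coumarinate should re-close to the lactone on the mild acidification, which is kept weak so that the 5-OH does not add to the prenyl alkene.

**Compound list**
1 | 2-(2,4-dihydroxyphenyl)acetic acid | OC(=O)Cc1ccc(O)cc1O | starting material
2 | benzyl 2-(2,4-dihydroxyphenyl)acetate | O=C(Cc1ccc(O)cc1O)OCc1ccccc1 | intermediate
3 | benzyl 2-[2,4-bis(pivaloyloxy)phenyl]acetate | CC(C)(C)C(=O)Oc1ccc(CC(=O)OCc2ccccc2)c(OC(=O)C(C)(C)C)c1 | intermediate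
4 | 2-[2,4-bis(pivaloyloxy)phenyl]acetic acid | CC(C)(C)C(=O)Oc1ccc(CC(=O)O)c(OC(=O)C(C)(C)C)c1 | intermediate
5 | 2-hydroxy-4-methoxybenzaldehyde | COc1ccc(C=O)c(O)c1 | starting material
6 | 4-methoxy-2-(methoxymethoxy)benzaldehyde | COCOc1cc(OC)ccc1C=O | intermediate
7 | (E)-2-[2,4-bis(pivaloyloxy)phenyl]-3-[4-methoxy-2-(methoxymethoxy)phenyl]prop-2-enoic acid | COCOc1cc(OC)ccc1/C=C(/C(=O)O)c1ccc(OC(=O)C(C)(C)C)cc1OC(=O)C(C)(C)C | intermediate
8 | (Z)-2-[2,4-bis(pivaloyloxy)phenyl]-3-[4-methoxy-2-(methoxymethoxy)phenyl]prop-2-enoic acid (formed in step 6, not isolated) | COCOc1cc(OC)ccc1/C=C(\C(=O)O)c1ccc(OC(=O)C(C)(C)C)cc1OC(=O)C(C)(C)C | intermediate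
9 | 3-[2,4-bis(pivaloyloxy)phenyl]-7-methoxy-5-(methoxymethoxy)coumarin | COCOc1cc(OC)cc2oc(=O)c(-c3ccc(OC(=O)C(C)(C)C)cc3OC(=O)C(C)(C)C)cc12 | intermediate
10 | 3-[2,4-bis(pivaloyloxy)phenyl]-5-hydroxy-7-methoxycoumarin | COc1cc(O)c2cc(-c3ccc(OC(=O)C(C)(C)C)cc3OC(=O)C(C)(C)C)c(=O)oc2c1 | intermediate
11 | 3-[2,4-bis(pivaloyloxy)phenyl]-7-methoxy-5-(2-methylbut-3-yn-2-yloxy)coumarin | COc1cc(OC(C)(C)C#C)c2cc(-c3ccc(OC(=O)C(C)(C)C)cc3OC(=O)C(C)(C)C)c(=O)oc2c1 | intermediate
12 | 3-[2,4-bis(pivaloyloxy)phenyl]-7-methoxy-5-(2-methylbut-3-en-2-yloxy)coumarin | COc1cc(OC(C)(C)C=C)c2cc(-c3ccc(OC(=O)C(C)(C)C)cc3OC(=O)C(C)(C)C)c(=O)oc2c1 | intermediate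
13 | 3-[2,4-bis(pivaloyloxy)phenyl]-7-methoxy-6-(3-methylbut-2-enyl)-6H-chromene-2,5-dione (ortho-dienone, racemic at C6, formed in step 10, not isolated) | COC1=CC2=C(C=C(c3ccc(OC(=O)C(C)(C)C)cc3OC(=O)C(C)(C)C)C(=O)O2)C(=O)C1CC=C(C)C | intermediate
14 | 3-[2,4-bis(pivaloyloxy)phenyl]-5-hydroxy-7-methoxy-6-(3-methylbut-2-enyl)coumarin | COc1cc2oc(=O)c(-c3ccc(OC(=O)C(C)(C)C)cc3OC(=O)C(C)(C)C)cc2c(O)c1CC=C(C)C | intermediate
15 | 3-(2,4-dihydroxyphenyl)-5-hydroxy-7-methoxy-6-(3-methylbut-2-enyl)coumarin | COc1cc2oc(=O)c(-c3ccc(O)cc3O)cc2c(O)c1CC=C(C)C | target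

**Step count**
Total: 11 steps. Longest linear sequence: 10 steps (steps 1, 2, 3, 5, 6, 7, 8, 9, 10, 11, from compound 1).

**Steps most likely to fail**

1. Step 6 (Proposed new method). The sensitised equilibration may settle on the E side faster than the Z-acid cyclises. The carboxylate may add ipso at C5 with loss of the MOM-oxy group. Singlet oxygen may cleave the electron-rich alkene. Fallback with known chemistry, setting out from acid 4 and returning at coumarin 9: commercial 2,4,6-trihydroxybenzaldehyde would be mono-methylated at its only non-chelated hydroxyl (MeI, K2CO3, DMF) to 2,6-dihydroxy-4-methoxybenzaldehyde F1. One of the two equivalent chelated hydroxyls would then be protected (MOMCl, iPr2NEt, CH2Cl2) to give 2-hydroxy-4-methoxy-6-(methoxymethoxy)benzaldehyde F2. A Perkin–Oglialoro coumarin synthesis of F2 with 4 (Ac2O, Et3N, 110 °C) would form the C3=C4 bond and close the lactone from the pre-installed phenol oxygen, giving 9 directly.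

2. Step 5. Addition to the electron-rich aldehyde may be slow, and at the temperature needed the ortho pivalate may undergo acyl exchange followed by lactonisation onto ring B, or the acetal may be lost to the acetic acid formed. Fallback setting out from acid 4 and aldehyde 6 and returning at acid 7: 4 would be alkylated at the carboxylate (allyl bromide, KHCO3, DMF) to allyl 2-[2,4-bis(pivaloyloxy)phenyl]acetate F3. Its lithium enolate (LiHMDS, THF, −78 °C) would be added to 6 and the aldolate trapped with Ac2O to give allyl 3-acetoxy-2-[2,4-bis(pivaloyloxy)phenyl]-3-[4-methoxy-2-(methoxymethoxy)phenyl]propanoate F4. Elimination with DBU would give allyl (E)-2-[2,4-bis(pivaloyloxy)phenyl]-3-[4-methoxy-2-(methoxymethoxy)phenyl]prop-2-enoate F5. Pd(PPh3)4/PhSiH3 would remove the allyl group without touching the alkene and give 7; any Z ester formed would lead to 8, which step 6 also accepts.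

3. Step 10. The tertiary allyl ether may fragment to phenol 10 and isoprene before it rearranges, or the allyl group may travel to C8 through C4a by a Claisen–Cope sequence. Fallback setting out from phenol 10 and returning at 14: O-alkylation with prenyl bromide (K2CO3, acetone) would give 3-[2,4-bis(pivaloyloxy)phenyl]-7-methoxy-5-(3-methylbut-2-enyloxy)coumarin F6. Its ionisation on montmorillonite K10 (CH2Cl2, 0 °C → rt) would bring about the known dissociative 1,3-shift of aryl prenyl ethers to the ortho carbon C6, giving 14 without a sigmatropic step.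

**Further compounds**
F1 | step 6 | 2,6-dihydroxy-4-methoxybenzaldehyde | COc1cc(O)c(C=O)c(O)c1
F2 | step 6 | 2-hydroxy-4-methoxy-6-(methoxymethoxy)benzaldehyde | COCOc1cc(OC)cc(O)c1C=O
F3 | step 5 | allyl 2-[2,4-bis(pivaloyloxy)phenyl]acetate | C=CCOC(=O)Cc1ccc(OC(=O)C(C)(C)C)cc1OC(=O)C(C)(C)C
F4 | step 5 | allyl 3-acetoxy-2-[2,4-bis(pivaloyloxy)phenyl]-3-[4-methoxy-2-(methoxymethoxy)phenyl]propanoate (racemic mixture of diastereomers) | COCOc1cc(OC)ccc1C(OC(C)=O)C(C(=O)OCC=C)c1ccc(OC(=O)C(C)(C)C)cc1OC(=O)C(C)(C)C
F5 | step 5 | allyl (E)-2-[2,4-bis(pivaloyloxy)phenyl]-3-[4-methoxy-2-(methoxymethoxy)phenyl]prop-2-enoate | COCOc1cc(OC)ccc1/C=C(/C(=O)OCC=C)c1ccc(OC(=O)C(C)(C)C)cc1OC(=O)C(C)(C)C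
F6 | step 10 | 3-[2,4-bis(pivaloyloxy)phenyl]-7-methoxy-5-(3-methylbut-2-enyloxy)coumarin | COc1cc(OCC=C(C)C)c2cc(-c3ccc(OC(=O)C(C)(C)C)cc3OC(=O)C(C)(C)C)c(=O)oc2c1
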